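**Retrosynthetic overview**

1. Locants are carotenoid locants, primed for the ring that carries CH2CH=C(CH2OH)2 (ring B). C2 is R and C2' is S, so rings A and B are antipodal 2-alkyl end groups; both come from one achiral diene by the same cycloaddition run with enantiomeric catalysts.
2. C11=C12 and C11'=C12' are made by two Wittig reactions (ring A C20 phosphonium salt + C10 trienedial, then ring B C20 salt). C6–C7 and C6'–C7' are made by Stille coupling of the ring enol triflates with a C5 stannyl dienol. The side-chain C=C bonds are made by Wittig olefination.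
3. Enabling feature of ring B: the unsubstituted C3'H2–C4'H2 pair bridges the stereocentre C2' and C5', C6' is sp2 and can be an enol carbon, and C1' is one methyl short of quaternary. Ring B is therefore the [4+2] retron of the diene C5'=C6'(OSi)–C1'(Me)=C2' and a two-carbon dienophile.
4. The cycloaddition of that 2-silyloxy diene with acrolein (ethylene surrogate), catalytic and enantioselective, makes C4'–C5' and C2'–C3' and sets C2'. The formyl group is then excised, the enol silane is methylated at C1', and the ketone becomes the C6' enol triflate.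
5. Ring order: ring B (step 4), then ring A by the mirror-image cycloaddition (step 16). No other ring is formed.

Key step: step 4

The enantiomer of the oxazaborolidinium catalyst that gives the all-cis (1R,2R,5S) adduct needed for ring B is used in step 4 and the other in step 16, since both antipodal series are needed; the sense is to be confirmed on the first adduct.

Abbreviations: TIPS = tri(propan-2-yl)silyl; TBDPS = tert-butyl(diphenyl)silyl; Bn = benzyl; Tf = trifluoromethanesulfonyl; "oxazaborolidine" = 1-(2-methylphenyl)-3,3-diphenyltetrahydro-1H,3H-pyrrolo[1,2-c][1,3,2]oxazaborole (from diphenylprolinol), used as its Tf2NH salt.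

**Route**

Step 1
Reactants: 1 pentan-3-one; 2 3-(benzyloxy)propanal
Product: 4 7-(benzyloxy)-5-hydroxy-4-methylheptan-3-one (syn/anti mixture), via lithium enolate 3 (not isolated)
Conditions: LiN(iPr)2, THF, −78 °C; then 2, −78 °C; H2O quench
Reagents that add atoms: none
Why: Directed aldol addition of the preformed lithium enolate of the symmetrical ketone to the aldehyde; the two new stereocentres are formed unselectively and are both removed in step 2.

Step 2
Reactants: 4 7-(benzyloxy)-5-hydroxy-4-methylheptan-3-one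
Product: 6 (4E)-7-(benzyloxy)-4-methylhept-4-en-3-one, via β-mesyloxy ketone 5 (not isolated)
Conditions: MsCl, Et3N, CH2Cl2, 0 °C; then DBU, 0 °C → rt
Reagents that add atoms: none
Why: Mesylation and base-induced E1cB elimination give the conjugated trisubstituted enone, the (E)-isomer being thermodynamically favoured because the (Z)-isomer suffers allylic strain between the propanoyl group and the chain.

Step 3
Reactants: 6 (4E)-7-(benzyloxy)-4-methylhept-4-en-3-one
Product: 7 {[(2Z,4E)-7-(benzyloxy)-4-methylhepta-2,4-dien-3-yl]oxy}tri(propan-2-yl)silane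
Conditions: iPr3SiOTf, Et3N, CH2Cl2, −78 → 0 °C
Reagents that add atoms: tri(propan-2-yl)silyl trifluoromethanesulfonate, CC(C)[Si](C(C)C)(C(C)C)OS(=O)(=O)C(F)(F)F
Why: Soft enolisation and O-silylation (silyl enol ether formation) at the only α'-CH2 give the cross-conjugated 2-silyloxy diene, the (Z)-enol ether (methyl cis to oxygen, hence "outside" in the s-cis diene) being the usual outcome for ethyl ketones with silyl triflate and amine.

Step 4
Reactants: 7 {[(2Z,4E)-7-(benzyloxy)-4-methylhepta-2,4-dien-3-yl]oxy}tri(propan-2-yl)silane; 8 acrolein (prop-2-enal)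
Product: 9 (1R,2R,5S)-2-[2-(benzyloxy)ethyl]-3,5-dimethyl-4-(TIPS-oxy)cyclohex-3-ene-1-carbaldehyde
Conditions: oxazaborolidine (20 mol %; the enantiomer that gives the (1R,2R,5S) adduct), Tf2NH (20 mol %), CH2Cl2, −78 °C
Reagents that add atoms: none
Why: The protonated oxazaborolidine binds acrolein and lowers its LUMO, and the electron-rich 2-silyloxy diene adds in a concerted, asynchronous, suprafacial [4+2] cycloaddition in which the enol-ether β-carbon (future C5') bonds to the acrolein β-carbon (future C4') and the diene terminus C2' to the α-carbon (future C3'). The closest known reaction type is the oxazaborolidinium-catalysed enantioselective Diels–Alder reaction of 2-(trialkylsilyloxy)-1,3-dienes with α,β-unsaturated aldehydes and acrylates. Ring B is closed in the [4+2] cycloaddition mode, both ring bonds being made at once across the diene termini. The C2' stereocentre is set by the catalyst, which shields one face of the bound enal, acting together with the endo transition state; C5' (cis to the side chain, from the (Z)-enol ether and (E)-alkene geometries) and the formyl-bearing carbon (endo) are fixed relative to it but are erased in steps 12 and 5. The step needs endo and π-facial selectivity and the para/ortho orientation, which are secured by the 2-silyloxy donor (largest HOMO coefficient at the enol-ether carbon), by the "outside" placement of both terminal substituents and by the rigid catalyst–enal complex; a stepwise Mukaiyama–Michael/ring-closure course would give the same adduct.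

Step 5
Reactants: 9 (1R,2R,5S)-2-[2-(benzyloxy)ethyl]-3,5-dimethyl-4-(TIPS-oxy)cyclohex-3-ene-1-carbaldehyde
Product: 10 {[(3S,6S)-3-[2-(benzyloxy)ethyl]-2,6-dimethylcyclohex-1-en-1-yl]oxy}tri(propan-2-yl)silane
Conditions: RhCl(PPh3)3 (1.1 equiv), toluene, 110 °C
Reagents that add atoms: none
Why: Tsuji–Wilkinson decarbonylation (oxidative addition of the formyl C–H bond to rhodium, CO extrusion, C–H reductive elimination) turns the acrolein-derived unit into the plain CH2–CH2 of ring B, the enol silane and the benzyl ether being inert and the two remaining stereocentres untouched.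

Step 6
Reactants: 10 {[(3S,6S)-3-[2-(benzyloxy)ethyl]-2,6-dimethylcyclohex-1-en-1-yl]oxy}tri(propan-2-yl)silane
Product: 12 (3S,6S)-3-[2-(benzyloxy)ethyl]-2,2,6-trimethylcyclohexan-1-one, via sulfonium enolate 11 (not isolated)
Conditions: (Me2N)3S+ Me3SiF2− (TASF), THF, −78 °C; then MeI, −78 → 0 °C
Reagents that add atoms: iodomethane, CI
Why: Fluoride cleaves the enol silane to the tetrasubstituted "naked" enolate regiospecifically and its C-methylation (regiospecific enolate alkylation) completes the geminal dimethyl group, creating no stereocentre and leaving C3 untouched, while the C6 methine is epimerisable but becomes sp2 in step 12.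

Step 7
Reactants: 12 (3S,6S)-3-[2-(benzyloxy)ethyl]-2,2,6-trimethylcyclohexan-1-one
Product: 13 (3S,6S)-3-(2-hydroxyethyl)-2,2,6-trimethylcyclohexan-1-one
Conditions: H2 (1 atm), 10% Pd/C, EtOAc, rt
Reagents that add atoms: none
Why: Hydrogenolysis of the benzyl ether over palladium frees the primary alcohol, the hindered ketone being inert and no alkene being present at this stage.

Step 8
Reactants: 13 (3S,6S)-3-(2-hydroxyethyl)-2,2,6-trimethylcyclohexan-1-one
Product: 14 (3S,6S)-3-(2-iodoethyl)-2,2,6-trimethylcyclohexan-1-one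
Conditions: I2, PPh3, imidazole, CH2Cl2, 0 °C → rt
Reagents that add atoms: iodine, II
Why: Appel-type iodination converts the primary alcohol by SN2 displacement of the alkoxyphosphonium ion, remote from the stereocentres.

Step 9
Reactants: 14 (3S,6S)-3-(2-iodoethyl)-2,2,6-trimethylcyclohexan-1-one
Product: 15 {2-[(1S,4S)-2,2,4-trimethyl-3-oxocyclohexyl]ethyl}triphenylphosphonium iodide
Conditions: PPh3, MeCN, reflux
Reagents that add atoms: triphenylphosphine, c1ccc(cc1)P(c1ccccc1)c1ccccc1
Why: SN2 quaternisation of triphenylphosphine by the primary iodide gives the Wittig salt, the hindered ketone not interfering.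

Step 10
Reactants: 16 1,3-dihydroxyacetone (supplied as its dimer)
Product: 17 1,3-bis(TBDPS-oxy)propan-2-one
Conditions: tBuPh2SiCl, imidazole, DMF, rt
Reagents that add atoms: tert-butyl(chloro)diphenylsilane, CC(C)(C)[Si](Cl)(c1ccccc1)c1ccccc1
Why: Standard silylation of both primary hydroxyl groups of the monomeric ketone, into which the commercial dimer dissociates in DMF.

Step 11
Reactants: 15 {2-[(1S,4S)-2,2,4-trimethyl-3-oxocyclohexyl]ethyl}triphenylphosphonium iodide; 17 1,3-bis(TBDPS-oxy)propan-2-one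
Product: 19 (3S,6S)-3-[4-(TBDPS-oxy)-3-(TBDPS-oxymethyl)but-2-en-1-yl]-2,2,6-trimethylcyclohexan-1-one, via phosphorus ylide 18 (not isolated)
Conditions: NaN(SiMe3)2 (1.0 equiv), THF, −78 → 0 °C; then 17, −78 °C → rt
Reagents that add atoms: none
Why: Wittig olefination of the symmetrical ketone by the non-stabilised ylide gives the trisubstituted alkene without any E/Z question, the phosphonium α-CH2 being far more acidic than the hindered ring ketone and an intramolecular olefination being excluded because it would give a bridgehead alkene.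

Step 12
Reactants: 19 (3S,6S)-3-[4-(TBDPS-oxy)-3-(TBDPS-oxymethyl)but-2-en-1-yl]-2,2,6-trimethylcyclohexan-1-one
Product: 21 (5S)-5-[4-(TBDPS-oxy)-3-(TBDPS-oxymethyl)but-2-en-1-yl]-2,6,6-trimethylcyclohex-1-en-1-yl trifluoromethanesulfonate, via lithium enolate 20 (not isolated)
Conditions: LiN(iPr)2, THF, −78 → 0 °C; then PhNTf2, −78 °C → rt
Reagents that add atoms: N-phenylbis(trifluoromethanesulfonimide), O=S(=O)(N(c1ccccc1)S(=O)(=O)C(F)(F)F)C(F)(F)F
Why: Only C6 carries an α-hydrogen, so deprotonation and O-sulfonylation (enol triflate formation) give the tetrasubstituted enol triflate regiospecifically, removing the C6 stereocentre and leaving the side-chain-bearing stereocentre untouched.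

Step 13
Reactants: 22 (2E)-3-methylpent-2-en-4-yn-1-ol
Product: 23 (2E,4E)-3-methyl-5-(tributylstannyl)penta-2,4-dien-1-ol
Conditions: Bu3SnH, PdCl2(PPh3)2 (2 mol %), THF, 0 °C → rt
Reagents that add atoms: tributyltin hydride, CCCC[SnH](CCCC)CCCC
Why: Palladium-catalysed syn-hydrostannylation of the terminal alkyne places tin on the terminal carbon and gives the (E)-alkenylstannane, a minor internal regioisomer being removed by chromatography.

Step 14
Reactants: 21 (5S)-5-[4-(TBDPS-oxy)-3-(TBDPS-oxymethyl)but-2-en-1-yl]-2,6,6-trimethylcyclohex-1-en-1-yl trifluoromethanesulfonate; 23 (2E,4E)-3-methyl-5-(tributylstannyl)penta-2,4-dien-1-ol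
Product: 24 (2E,4E)-5-{(5S)-5-[4-(TBDPS-oxy)-3-(TBDPS-oxymethyl)but-2-en-1-yl]-2,6,6-trimethylcyclohex-1-en-1-yl}-3-methylpenta-2,4-dien-1-ol
Conditions: Pd2(dba)3 (5 mol %), AsPh3 (40 mol %), NMP, 60 °C
Reagents that add atoms: none
Why: Stille coupling (oxidative addition of zerovalent palladium to the enol triflate, transmetalation with retention of alkene geometry, reductive elimination) forms the C6'–C7' bond, the weakly donating arsine ligand speeding transmetalation at the hindered tetrasubstituted carbon and the free hydroxyl and silyl ethers being tolerated.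

Step 15
Reactants: 24 (2E,4E)-5-{(5S)-5-[4-(TBDPS-oxy)-3-(TBDPS-oxymethyl)but-2-en-1-yl]-2,6,6-trimethylcyclohex-1-en-1-yl}-3-methylpenta-2,4-dien-1-ol
Product: 25 [(2E,4E)-5-{(5S)-5-[4-(TBDPS-oxy)-3-(TBDPS-oxymethyl)but-2-en-1-yl]-2,6,6-trimethylcyclohex-1-en-1-yl}-3-methylpenta-2,4-dien-1-yl]triphenylphosphonium bromide
Conditions: Ph3P·HBr, CH2Cl2/MeOH, 0 °C → rt
Reagents that add atoms: triphenylphosphonium bromide, [Br-].c1ccc(cc1)[PH+](c1ccccc1)c1ccccc1
Why: Acid-promoted ionisation of the dienylic alcohol and capture of the pentadienyl cation by triphenylphosphine at the primary terminus (SN1-type phosphonium salt formation) give the thermodynamically preferred (2E,4E)-salt, the TBDPS ethers being chosen to withstand the weakly acidic reagent.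

Step 16
Reactants: 7 {[(2Z,4E)-7-(benzyloxy)-4-methylhepta-2,4-dien-3-yl]oxy}tri(propan-2-yl)silane; 8 acrolein (prop-2-enal)
Product: 26 (1S,2S,5R)-2-[2-(benzyloxy)ethyl]-3,5-dimethyl-4-(TIPS-oxy)cyclohex-3-ene-1-carbaldehyde
Conditions: oxazaborolidine (20 mol %; the enantiomer that gives the (1S,2S,5R) adduct), Tf2NH (20 mol %), CH2Cl2, −78 °C
Reagents that add atoms: none
Why: The same catalytic enantioselective Diels–Alder reaction as in step 4 with the antipodal catalyst gives the mirror-image all-cis adduct, whose side-chain-bearing carbon becomes the (R)-configured C2 of ring A.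

Step 17
Reactants: 26 (1S,2S,5R)-2-[2-(benzyloxy)ethyl]-3,5-dimethyl-4-(TIPS-oxy)cyclohex-3-ene-1-carbaldehyde
Product: 27 {[(3R,6R)-3-[2-(benzyloxy)ethyl]-2,6-dimethylcyclohex-1-en-1-yl]oxy}tri(propan-2-yl)silane
Conditions: RhCl(PPh3)3 (1.1 equiv), toluene, 110 °C
Reagents that add atoms: none
Why: Tsuji–Wilkinson decarbonylation as in step 5 removes the formyl group with the other stereocentres untouched.

Step 18
Reactants: 27 {[(3R,6R)-3-[2-(benzyloxy)ethyl]-2,6-dimethylcyclohex-1-en-1-yl]oxy}tri(propan-2-yl)silane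
Product: 29 (3R,6R)-3-[2-(benzyloxy)ethyl]-2,2,6-trimethylcyclohexan-1-one, via sulfonium enolate 28 (not isolated)
Conditions: (Me2N)3S+ Me3SiF2− (TASF), THF, −78 °C; then MeI, −78 → 0 °C
Reagents that add atoms: iodomethane, CI
Why: Regiospecific fluoride-induced enolate generation and C-methylation as in step 6 complete the geminal dimethyl group without touching C3.

Step 19
Reactants: 29 (3R,6R)-3-[2-(benzyloxy)ethyl]-2,2,6-trimethylcyclohexan-1-one
Product: 30 (3R,6R)-3-(2-hydroxyethyl)-2,2,6-trimethylcyclohexan-1-one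
Conditions: H2 (1 atm), 10% Pd/C, EtOAc, rt
Reagents that add atoms: none
Why: Hydrogenolysis of the benzyl ether as in step 7, the hindered ketone being inert.

Step 20
Reactants: 30 (3R,6R)-3-(2-hydroxyethyl)-2,2,6-trimethylcyclohexan-1-one
Product: 31 2-[(1R,4R)-2,2,4-trimethyl-3-oxocyclohexyl]acetaldehyde
Conditions: Dess–Martin periodinane, CH2Cl2, rt
Reagents that add atoms: none
Why: Dess–Martin oxidation gives the aldehyde under neutral conditions, the ring stereocentre being β to the new carbonyl and therefore not epimerisable.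

Step 21
Reactants: 31 2-[(1R,4R)-2,2,4-trimethyl-3-oxocyclohexyl]acetaldehyde
Product: 32 (3R,6R)-2,2,6-trimethyl-3-(3-methylbut-2-en-1-yl)cyclohexan-1-one
Conditions: iPrPPh3+ I−, n-BuLi, THF, 0 °C; then 31, −78 °C → rt
Reagents that add atoms: isopropyltriphenylphosphonium iodide, CC(C)[P+](c1ccccc1)(c1ccccc1)c1ccccc1.[I-]
Why: Wittig olefination of the aldehyde with isopropylidene(triphenyl)phosphorane installs the prenyl terminus, the hindered 2,2,6-trisubstituted ketone being unreactive towards the ylide.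

Step 22
Reactants: 32 (3R,6R)-2,2,6-trimethyl-3-(3-methylbut-2-en-1-yl)cyclohexan-1-one
Product: 34 (5R)-2,6,6-trimethyl-5-(3-methylbut-2-en-1-yl)cyclohex-1-en-1-yl trifluoromethanesulfonate, via lithium enolate 33 (not isolated)
Conditions: LiN(iPr)2, THF, −78 → 0 °C; then PhNTf2, −78 °C → rt
Reagents that add atoms: N-phenylbis(trifluoromethanesulfonimide), O=S(=O)(N(c1ccccc1)S(=O)(=O)C(F)(F)F)C(F)(F)F
Why: Regiospecific enol triflate formation as in step 12, the only α-hydrogen being at C6 and the prenyl alkene being inert.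

Step 23
Reactants: 34 (5R)-2,6,6-trimethyl-5-(3-methylbut-2-en-1-yl)cyclohex-1-en-1-yl trifluoromethanesulfonate; 23 (2E,4E)-3-methyl-5-(tributylstannyl)penta-2,4-dien-1-ol
Product: 35 (2E,4E)-3-methyl-5-[(5R)-2,6,6-trimethyl-5-(3-methylbut-2-en-1-yl)cyclohex-1-en-1-yl]penta-2,4-dien-1-ol
Conditions: Pd2(dba)3 (5 mol %), AsPh3 (40 mol %), NMP, 60 °C
Reagents that add atoms: none
Why: Stille coupling as in step 14 forms the C6–C7 bond with retention of the (E)-geometry of the stannane.

Step 24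
Reactants: 35 (2E,4E)-3-methyl-5-[(5R)-2,6,6-trimethyl-5-(3-methylbut-2-en-1-yl)cyclohex-1-en-1-yl]penta-2,4-dien-1-ol
Product: 36 {(2E,4E)-3-methyl-5-[(5R)-2,6,6-trimethyl-5-(3-methylbut-2-en-1-yl)cyclohex-1-en-1-yl]penta-2,4-dien-1-yl}triphenylphosphonium bromide
Conditions: Ph3P·HBr, MeOH, 0 °C → rt
Reagents that add atoms: triphenylphosphonium bromide, [Br-].c1ccc(cc1)[PH+](c1ccccc1)c1ccccc1
Why: SN1-type phosphonium salt formation as in step 15, the dienylic alcohol ionising far more readily than the isolated prenyl alkene is protonated by the weak acid.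

Step 25
Reactants: 36 {(2E,4E)-3-methyl-5-[(5R)-2,6,6-trimethyl-5-(3-methylbut-2-en-1-yl)cyclohex-1-en-1-yl]penta-2,4-dien-1-yl}triphenylphosphonium bromide; 37 (2E,4E,6E)-2,7-dimethylocta-2,4,6-trienedial
Product: 39 (2E,4E,6E,8E,10E,12E)-2,7,11-trimethyl-13-[(5R)-2,6,6-trimethyl-5-(3-methylbut-2-en-1-yl)cyclohex-1-en-1-yl]trideca-2,4,6,8,10,12-hexaenal, via phosphorus ylide 38 (not isolated)
Conditions: NaOMe, MeOH/CH2Cl2, 0 °C → rt, 37 (3 equiv, excess recovered); then heptane, reflux, dark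
Reagents that add atoms: none
Why: Wittig olefination of one formyl group of the symmetrical dialdehyde (used in excess to suppress double condensation) by the semi-stabilised allylic ylide forms C11=C12, and thermal equilibration should convert any (11Z)-isomer into the all-E aldehyde.

Step 26
Reactants: 39 (2E,4E,6E,8E,10E,12E)-2,7,11-trimethyl-13-[(5R)-2,6,6-trimethyl-5-(3-methylbut-2-en-1-yl)cyclohex-1-en-1-yl]trideca-2,4,6,8,10,12-hexaenal; 25 ring B C20 triphenylphosphonium bromide
Product: 41 (2R,2'S)-2'-[4-(TBDPS-oxy)-3-(TBDPS-oxymethyl)but-2-en-1-yl]-2-(3-methylbut-2-en-1-yl)-β,β-carotene, via phosphorus ylide 40 (not isolated)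
Conditions: NaOMe, MeOH/CH2Cl2, 0 °C → rt; then heptane, reflux, dark, argon
Reagents that add atoms: none
Why: The second Wittig olefination forms C11'=C12' and joins the two halves, thermal equilibration of the Z/E mixture being expected to give the all-E polyene as is usual in phosphonium salt/C10-dialdehyde carotenoid assembly, with both stereocentres remote and unaffected.

Step 27
Reactants: 41 (2R,2'S)-2'-[4-(TBDPS-oxy)-3-(TBDPS-oxymethyl)but-2-en-1-yl]-2-(3-methylbut-2-en-1-yl)-β,β-carotene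
Product: 42 (2R,2'S)-2'-[4-hydroxy-3-(hydroxymethyl)but-2-en-1-yl]-2-(3-methylbut-2-en-1-yl)-β,β-carotene (CNP0213288.1)
Conditions: Bu4NF, THF, 0 °C → rt, dark, argon
Reagents that add atoms: none
Why: Fluoride-mediated desilylation frees both primary allylic hydroxyl groups under conditions that leave the polyene and both stereocentres untouched.

**Compound list**

1 | pentan-3-one | CCC(=O)CC | starting material
2 | 3-(benzyloxy)propanal | O=CCCOCc1ccccc1 | starting material
3 | lithium pent-2-en-3-olate (E/Z mixture; not isolated) | CC=C([O-])CC.[Li+] | intermediate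
4 | 7-(benzyloxy)-5-hydroxy-4-methylheptan-3-one (syn/anti mixture, racemic) | CCC(=O)C(C)C(O)CCOCc1ccccc1 | intermediate
5 | 1-(benzyloxy)-4-methyl-5-oxoheptan-3-yl methanesulfonate (diastereomer mixture; not isolated) | CCC(=O)C(C)C(OS(C)(=O)=O)CCOCc1ccccc1 | intermediate
6 | (4E)-7-(benzyloxy)-4-methylhept-4-en-3-one | CCC(=O)/C(C)=C/CCOCc1ccccc1 | intermediate
7 | {[(2Z,4E)-7-(benzyloxy)-4-methylhepta-2,4-dien-3-yl]oxy}tri(propan-2-yl)silane | C/C=C(\O[Si](C(C)C)(C(C)C)C(C)C)/C(C)=C/CCOCc1ccccc1 | intermediate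
8 | acrolein (prop-2-enal) | C=CC=O | starting material
9 | (1R,2R,5S)-2-[2-(benzyloxy)ethyl]-3,5-dimethyl-4-{[tri(propan-2-yl)silyl]oxy}cyclohex-3-ene-1-carbaldehyde (all-cis) | C[C@H]1C[C@@H](C=O)[C@@H](CCOCc2ccccc2)C(C)=C1O[Si](C(C)C)(C(C)C)C(C)C | intermediate
10 | {[(3S,6S)-3-[2-(benzyloxy)ethyl]-2,6-dimethylcyclohex-1-en-1-yl]oxy}tri(propan-2-yl)silane | C[C@H]1CC[C@@H](CCOCc2ccccc2)C(C)=C1O[Si](C(C)C)(C(C)C)C(C)C | intermediate
11 | tris(dimethylamino)sulfonium (3S,6S)-3-[2-(benzyloxy)ethyl]-2,6-dimethylcyclohex-1-en-1-olate (not isolated) | C[C@H]1CC[C@@H](CCOCc2ccccc2)C(C)=C1[O-].CN(C)[S+](N(C)C)N(C)C | intermediate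
12 | (3S,6S)-3-[2-(benzyloxy)ethyl]-2,2,6-trimethylcyclohexan-1-one (3,6-cis; the C6 epimer would serve equally) | O=C1[C@@H](C)CC[C@@H](CCOCc2ccccc2)C1(C)C | intermediate
13 | (3S,6S)-3-(2-hydroxyethyl)-2,2,6-trimethylcyclohexan-1-one | O=C1[C@@H](C)CC[C@@H](CCO)C1(C)C | intermediate
14 | (3S,6S)-3-(2-iodoethyl)-2,2,6-trimethylcyclohexan-1-one | O=C1[C@@H](C)CC[C@@H](CCI)C1(C)C | intermediate
15 | {2-[(1S,4S)-2,2,4-trimethyl-3-oxocyclohexyl]ethyl}triphenylphosphonium iodide | O=C1[C@@H](C)CC[C@@H](CC[P+](c2ccccc2)(c2ccccc2)c2ccccc2)C1(C)C.[I-] | intermediate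
16 | 1,3-dihydroxyacetone (1,3-dihydroxypropan-2-one, supplied as its dimer) | OCC(=O)CO | starting material
17 | 1,3-bis{[tert-butyl(diphenyl)silyl]oxy}propan-2-one | O=C(CO[Si](c1ccccc1)(c1ccccc1)C(C)(C)C)CO[Si](c1ccccc1)(c1ccccc1)C(C)(C)C | intermediate
18 | (3S,6S)-2,2,6-trimethyl-3-[2-(triphenylphosphoranylidene)ethyl]cyclohexan-1-one (ylide; not isolated) | O=C1[C@@H](C)CC[C@@H](CC=P(c2ccccc2)(c2ccccc2)c2ccccc2)C1(C)C | intermediate
19 | (3S,6S)-3-[4-{[tert-butyl(diphenyl)silyl]oxy}-3-({[tert-butyl(diphenyl)silyl]oxy}methyl)but-2-en-1-yl]-2,2,6-trimethylcyclohexan-1-one | O=C1[C@@H](C)CC[C@@H](CC=C(CO[Si](c2ccccc2)(c2ccccc2)C(C)(C)C)CO[Si](c2ccccc2)(c2ccccc2)C(C)(C)C)C1(C)C | intermediate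
20 | lithium (5S)-5-[4-{[tert-butyl(diphenyl)silyl]oxy}-3-({[tert-butyl(diphenyl)silyl]oxy}methyl)but-2-en-1-yl]-2,6,6-trimethylcyclohex-1-en-1-olate (not isolated) | [Li+].[O-]C1=C(C)CC[C@@H](CC=C(CO[Si](c2ccccc2)(c2ccccc2)C(C)(C)C)CO[Si](c2ccccc2)(c2ccccc2)C(C)(C)C)C1(C)C | intermediate
21 | (5S)-5-[4-{[tert-butyl(diphenyl)silyl]oxy}-3-({[tert-butyl(diphenyl)silyl]oxy}methyl)but-2-en-1-yl]-2,6,6-trimethylcyclohex-1-en-1-yl trifluoromethanesulfonate | O=S(=O)(OC1=C(C)CC[C@@H](CC=C(CO[Si](c2ccccc2)(c2ccccc2)C(C)(C)C)CO[Si](c2ccccc2)(c2ccccc2)C(C)(C)C)C1(C)C)C(F)(F)F | intermediate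
22 | (2E)-3-methylpent-2-en-4-yn-1-ol | C#C/C(C)=C/CO | starting material
23 | (2E,4E)-3-methyl-5-(tributylstannyl)penta-2,4-dien-1-ol | CCCC[Sn](CCCC)(CCCC)/C=C/C(C)=C/CO | intermediate
24 | (2E,4E)-5-{(5S)-5-[4-{[tert-butyl(diphenyl)silyl]oxy}-3-({[tert-butyl(diphenyl)silyl]oxy}methyl)but-2-en-1-yl]-2,6,6-trimethylcyclohex-1-en-1-yl}-3-methylpenta-2,4-dien-1-ol | OC/C=C(C)/C=C/C1=C(C)CC[C@@H](CC=C(CO[Si](c2ccccc2)(c2ccccc2)C(C)(C)C)CO[Si](c2ccccc2)(c2ccccc2)C(C)(C)C)C1(C)C | intermediate
25 | [(2E,4E)-5-{(5S)-5-[4-{[tert-butyl(diphenyl)silyl]oxy}-3-({[tert-butyl(diphenyl)silyl]oxy}methyl)but-2-en-1-yl]-2,6,6-trimethylcyclohex-1-en-1-yl}-3-methylpenta-2,4-dien-1-yl]triphenylphosphonium bromide | C(/C=C(C)/C=C/C1=C(C)CC[C@@H](CC=C(CO[Si](c2ccccc2)(c2ccccc2)C(C)(C)C)CO[Si](c2ccccc2)(c2ccccc2)C(C)(C)C)C1(C)C)[P+](c1ccccc1)(c1ccccc1)c1ccccc1.[Br-] | intermediate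
26 | (1S,2S,5R)-2-[2-(benzyloxy)ethyl]-3,5-dimethyl-4-{[tri(propan-2-yl)silyl]oxy}cyclohex-3-ene-1-carbaldehyde (all-cis) | C[C@@H]1C[C@H](C=O)[C@H](CCOCc2ccccc2)C(C)=C1O[Si](C(C)C)(C(C)C)C(C)C | intermediate
27 | {[(3R,6R)-3-[2-(benzyloxy)ethyl]-2,6-dimethylcyclohex-1-en-1-yl]oxy}tri(propan-2-yl)silane | C[C@@H]1CC[C@H](CCOCc2ccccc2)C(C)=C1O[Si](C(C)C)(C(C)C)C(C)C | intermediate
28 | tris(dimethylamino)sulfonium (3R,6R)-3-[2-(benzyloxy)ethyl]-2,6-dimethylcyclohex-1-en-1-olate (not isolated) | C[C@@H]1CC[C@H](CCOCc2ccccc2)C(C)=C1[O-].CN(C)[S+](N(C)C)N(C)C | intermediate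
29 | (3R,6R)-3-[2-(benzyloxy)ethyl]-2,2,6-trimethylcyclohexan-1-one | O=C1[C@H](C)CC[C@H](CCOCc2ccccc2)C1(C)C | intermediate
30 | (3R,6R)-3-(2-hydroxyethyl)-2,2,6-trimethylcyclohexan-1-one | O=C1[C@H](C)CC[C@H](CCO)C1(C)C | intermediate
31 | 2-[(1R,4R)-2,2,4-trimethyl-3-oxocyclohexyl]acetaldehyde | O=C1[C@H](C)CC[C@H](CC=O)C1(C)C | intermediate
32 | (3R,6R)-2,2,6-trimethyl-3-(3-methylbut-2-en-1-yl)cyclohexan-1-one | O=C1[C@H](C)CC[C@H](CC=C(C)C)C1(C)C | intermediate
33 | lithium (5R)-2,6,6-trimethyl-5-(3-methylbut-2-en-1-yl)cyclohex-1-en-1-olate (not isolated) | [Li+].[O-]C1=C(C)CC[C@H](CC=C(C)C)C1(C)C | intermediate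
34 | (5R)-2,6,6-trimethyl-5-(3-methylbut-2-en-1-yl)cyclohex-1-en-1-yl trifluoromethanesulfonate | CC(C)=CC[C@H]1CCC(C)=C(OS(=O)(=O)C(F)(F)F)C1(C)C | intermediate
35 | (2E,4E)-3-methyl-5-[(5R)-2,6,6-trimethyl-5-(3-methylbut-2-en-1-yl)cyclohex-1-en-1-yl]penta-2,4-dien-1-ol | CC(C)=CC[C@H]1CCC(C)=C(/C=C/C(C)=C/CO)C1(C)C | intermediate
36 | {(2E,4E)-3-methyl-5-[(5R)-2,6,6-trimethyl-5-(3-methylbut-2-en-1-yl)cyclohex-1-en-1-yl]penta-2,4-dien-1-yl}triphenylphosphonium bromide | CC(C)=CC[C@H]1CCC(C)=C(/C=C/C(C)=C/C[P+](c2ccccc2)(c2ccccc2)c2ccccc2)C1(C)C.[Br-] | intermediate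
37 | (2E,4E,6E)-2,7-dimethylocta-2,4,6-trienedial | O=C/C(C)=C/C=C/C=C(C)/C=O | starting material
38 | {(2E,4E)-3-methyl-5-[(5R)-2,6,6-trimethyl-5-(3-methylbut-2-en-1-yl)cyclohex-1-en-1-yl]penta-2,4-dien-1-ylidene}triphenylphosphorane (ylide; not isolated) | CC(C)=CC[C@H]1CCC(C)=C(/C=C/C(C)=C/C=P(c2ccccc2)(c2ccccc2)c2ccccc2)C1(C)C | intermediate
39 | (2E,4E,6E,8E,10E,12E)-2,7,11-trimethyl-13-[(5R)-2,6,6-trimethyl-5-(3-methylbut-2-en-1-yl)cyclohex-1-en-1-yl]trideca-2,4,6,8,10,12-hexaenal | CC(C)=CC[C@H]1CCC(C)=C(/C=C/C(C)=C/C=C/C(C)=C/C=C/C=C(C)/C=O)C1(C)C | intermediate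
40 | ylide of 25: [(2E,4E)-5-{(5S)-5-[4-{[tert-butyl(diphenyl)silyl]oxy}-3-({[tert-butyl(diphenyl)silyl]oxy}methyl)but-2-en-1-yl]-2,6,6-trimethylcyclohex-1-en-1-yl}-3-methylpenta-2,4-dien-1-ylidene]triphenylphosphorane (not isolated) | c1ccccc1P(=C/C=C(C)/C=C/C2=C(C)CC[C@@H](CC=C(CO[Si](c3ccccc3)(c3ccccc3)C(C)(C)C)CO[Si](c3ccccc3)(c3ccccc3)C(C)(C)C)C2(C)C)(c1ccccc1)c1ccccc1 | intermediate
41 | (2R,2'S)-2'-[4-{[tert-butyl(diphenyl)silyl]oxy}-3-({[tert-butyl(diphenyl)silyl]oxy}methyl)but-2-en-1-yl]-2-(3-methylbut-2-en-1-yl)-β,β-carotene (all-E) | CC(C)=CC[C@H]1CCC(C)=C(/C=C/C(C)=C/C=C/C(C)=C/C=C/C=C(C)/C=C/C=C(C)/C=C/C2=C(C)CC[C@@H](CC=C(CO[Si](c3ccccc3)(c3ccccc3)C(C)(C)C)CO[Si](c3ccccc3)(c3ccccc3)C(C)(C)C)C2(C)C)C1(C)C | intermediate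
42 | (2R,2'S)-2'-[4-hydroxy-3-(hydroxymethyl)but-2-en-1-yl]-2-(3-methylbut-2-en-1-yl)-β,β-carotene, all-E (CNP0213288.1) | CC(C)=CC[C@H]1CCC(C)=C(/C=C/C(C)=C/C=C/C(C)=C/C=C/C=C(C)/C=C/C=C(C)/C=C/C2=C(C)CC[C@@H](CC=C(CO)CO)C2(C)C)C1(C)C | target

**Step count and risks**

Total step count: 27. Longest linear sequence: 15 steps (1–9, 11, 12, 14, 15, 26, 27; the ring A branch 1–3, 16–27 is equally long).

Steps most likely to fail:

1. Step 4. The tetrasubstituted silyloxy diene may react with insufficient endo or π-facial selectivity; because the formyl carbon is later excised, any exo adduct erodes the enantiomeric purity at C2'. The strongly acidic catalyst may also desilylate the diene. Fallback (auxiliary control instead of catalyst control): the route sets out from 7, which is combined with (4S)-3-acryloyl-4-benzyl-1,3-oxazolidin-2-one and Et2AlCl in CH2Cl2 at −78 °C. In the aluminium-chelated s-cis imide the diene should add endo and anti to the benzyl group, giving the N-acyloxazolidinone cycloadduct F1. Reductive removal of the auxiliary with LiBH4 gives the primary alcohol F2, and Dess–Martin oxidation (NaHCO3 buffer) returns to the route at 9.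

2. Step 14. Oxidative addition and transmetalation at the tetrasubstituted enol triflate flanked by a quaternary carbon may be slow, so that triflate hydrolysis and stannane homocoupling take over. Fallback (carbonylation and olefination instead of cross-coupling): the route sets out from 21, which undergoes palladium-catalysed reductive carbonylation (Pd(PPh3)4, CO, Bu3SnH, THF, 50 °C) to the ring B cyclohexenecarbaldehyde F4. Horner–Wadsworth–Emmons olefination with triethyl 3-methyl-4-phosphonocrotonate (NaH, THF) gives the (2E,4E)-dienoate F5, and iBu2AlH reduction (CH2Cl2, −78 °C) returns to the route at 24.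

3. Step 6. Proton transfer between the naked enolate and the product ketone may lead to methylation at C6 or to O-methylation, and the hindered enolate carbon may alkylate slowly. Fallback (cyclopropanation and ring opening instead of enolate alkylation): the route sets out from 10, whose enol silane is cyclopropanated under Simmons–Smith conditions (Et2Zn, CH2I2, CH2Cl2, 0 °C), anti to the two ring substituents, to the silyloxycyclopropane F3. Fluoride-induced opening of the cyclopropanol (Bu4NF, THF), with cleavage of the bond to the CH2 carbon, delivers the second methyl group and returns to the route at 12.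

Further compounds
F1 | step 4 | (4S)-4-benzyl-3-{[(1R,2R,5S)-2-[2-(benzyloxy)ethyl]-3,5-dimethyl-4-{[tri(propan-2-yl)silyl]oxy}cyclohex-3-en-1-yl]carbonyl}-1,3-oxazolidin-2-one | C[C@H]1C[C@@H](C(=O)N2[C@@H](Cc3ccccc3)COC2=O)[C@@H](CCOCc2ccccc2)C(C)=C1O[Si](C(C)C)(C(C)C)C(C)C
F2 | step 4 | [(1R,2R,5S)-2-[2-(benzyloxy)ethyl]-3,5-dimethyl-4-{[tri(propan-2-yl)silyl]oxy}cyclohex-3-en-1-yl]methanol | C[C@H]1C[C@@H](CO)[C@@H](CCOCc2ccccc2)C(C)=C1O[Si](C(C)C)(C(C)C)C(C)C
F3 | step 6 | {[(1S,2S,5S,6S)-5-[2-(benzyloxy)ethyl]-2,6-dimethylbicyclo[4.1.0]heptan-1-yl]oxy}tri(propan-2-yl)silane (methylene bridge anti to the C2 methyl and the C5 side chain) | C[C@H]1CC[C@@H](CCOCc2ccccc2)[C@]3(C)C[C@]13O[Si](C(C)C)(C(C)C)C(C)C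
F4 | step 14 | (5S)-5-[4-{[tert-butyl(diphenyl)silyl]oxy}-3-({[tert-butyl(diphenyl)silyl]oxy}methyl)but-2-en-1-yl]-2,6,6-trimethylcyclohex-1-ene-1-carbaldehyde | O=CC1=C(C)CC[C@@H](CC=C(CO[Si](c2ccccc2)(c2ccccc2)C(C)(C)C)CO[Si](c2ccccc2)(c2ccccc2)C(C)(C)C)C1(C)C
F5 | step 14 | ethyl (2E,4E)-5-{(5S)-5-[4-{[tert-butyl(diphenyl)silyl]oxy}-3-({[tert-butyl(diphenyl)silyl]oxy}methyl)but-2-en-1-yl]-2,6,6-trimethylcyclohex-1-en-1-yl}-3-methylpenta-2,4-dienoate | CCOC(=O)/C=C(C)/C=C/C1=C(C)CC[C@@H](CC=C(CO[Si](c2ccccc2)(c2ccccc2)C(C)(C)C)CO[Si](c2ccccc2)(c2ccccc2)C(C)(C)C)C1(C)C
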